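With time, product in Saturday's run flattens, and the balance of substrate, the smaller charge, still shows 91.6% of it not turned into product at 6.00 h. So something other than a shortage of substrate stops Saturday's run; call it a clock.

| flask | substrate | partner | free catalyst | remark | time |
|---|---|---|---|---|---|
| Saturday's | 10 mM | 20 mM | 100 µM | run made earlier |  |
| Tuesday's | 10 mM | 20 mM | 150 µM | run made earlier |  |
| birch | 10 mM | 20.0 mM | 100 µM | everything together at the start | 10 h |
| cedar | 10 mM (fed, over 4.0 h) | 20.0 mM | 100 µM | all else is in the flask from the start; the feed brings no volume worth counting | 10 h |
| alder | 10 mM | 20.0 mM (fed, over 4.0 h) | 100 µM | all else is in the flask from the start; the feed brings no volume worth counting | 10 h |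
| oak | 10 mM (fed, over 1.0 h) | 20.0 mM | 100 µM | all else is in the flask from the start; the feed brings no volume worth counting | 10 h |

| run | time / h | product / % |
|---|---|---|
| Saturday's | 0.500 | 3.9 |
| Saturday's | 0.833 | 4.9 |
| Saturday's | 1.50 | 6.0 |
| Saturday's | 3.00 | 7.6 |
| Saturday's | 6.00 | 8.4 |
| Tuesday's | 0.250 | 2.2 |
| Tuesday's | 0.833 | 7.8 |
| Tuesday's | 1.33 | 9.6 |
| Tuesday's | 2.00 | 10.6 |
| Tuesday's | 3.00 | 11.8 |

(each reading ± 0.5 percentage points)

- the flask with the highest amount of product, in percent of the substrate charged ("all alike" if they lie within 1.5 percentage points) (birch / cedar / alder / oak / all alike)
- final product, as a percentage of the substrate charged, in birch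
- final product, as a percentage of the substrate charged, in cedar
- final product, as a percentage of the substrate charged, in alder
- final product, as a percentage of the substrate charged, in oak

- what was read earlier has a scatter of 0.5 percentage points, one standard deviation

Read the two tables against each other. In the row at 0.833 h, Tuesday's product is 1.59 times Saturday's. In the row at 3.00 h it is 1.55 times, and the catalyst ratio is 1.50. Within the scatter, product therefore scales with the catalyst charged at both times, and these two runs show no change in the stopping time.

Saturday's first row gives a mean early rate of 0.0780 /h of the charge over that first interval. Dividing Saturday's last reading, taken as the plateau, by it gives 1.08 h. This W, the time at the early rate that makes the plateau, is the working time, a time constant read from the readings.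

Birch repeats Saturday's recipe, so the reckoning here gives 8.4%. Taking the rate as first order in substrate, an assumption of this reckoning, substrate fed evenly over a time t_f meets a clock already running, so the plateau is multiplied by the share s = (W/t_f)(1 − e^(−t_f/W)). That share is 0.263 for cedar, whose feed outlasts W, giving 2.21%, and 0.651 for oak, giving 5.47%. On this reckoning the shares for cedar and oak are the same whether catalyst or partner carries the clock, and Saturday's and Tuesday's runs do not separate the two. Alder is the test: with the rate also first order in partner, alder matches cedar if catalyst carries the clock, and it stands at 8.4% if partner carries it, each portion of partner then lasting W on average whenever it enters.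

The forecast, which reads “I assume clock death and rate first-order in each reactant”, gives birch 8.3%, cedar 2%, alder 2% and oak 5.2%.

The flasks give birch 7.46%, cedar 3.45%, alder 16.1% and oak 5.51%, so alder stands highest, at twice birch's product.

    substrate + free catalyst → catalyst intermediate A (k = 77.9 /M/min)
    catalyst intermediate A ⇌ catalyst intermediate B (K = 91.7, k = 0.236 /min)
    partner + catalyst intermediate B ⇌ catalyst intermediate C (K = 67.0 /M, k = 70.1 /M/min)
    catalyst intermediate C → catalyst intermediate D (k = 4.59 /min)
    catalyst intermediate D → free catalyst + product (k = 7.41 /min)
    partner → decomposed reagent (k = 0.0410 /min)

The step from partner to decomposed reagent has a half-life of 0.28 h by that step alone in birch, and birch holds 19.3 mM of decomposed reagent at 10.0 h. The neighbour is cedar with 0.40 mM of free catalyst, which is 4.00 times the charge. The same share and a plateau scaled with the catalyst reckon 8.83%, and the neighbour gives 10.6%. At 10.0 h the neighbour's partner stands at 0%, and catalyst intermediate B, the resting state, holds 3.96% of the substrate charged.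

(The numbers in the tables stem from a simulated flask with constants of no real substance; noise was put on by code.)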